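A direct plan would take the octalin from the chiral pool: (+)-sclareolide (A1) would be opened to the Δ8,9 ester and lengthened stepwise to terminal alkyne A2. The alkyne would be difunctionalized to the Z-allylic alcohol with a 3-furyl ketone attached, asymmetric reduction would give furyl diol A3, and the furan would be photooxygenated to the butenolide. Its weakest steps would be the lengthening of A1 to A2 (several operations, no gain in complexity), the regio- and stereodefined difunctionalization of a terminal alkyne (no reliable method; the β,γ-unsaturated ketone formed would slip into conjugation), and the singlet-oxygen oxidation of A3 (the tetrasubstituted C8=C9 alkene would compete by an ene reaction).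

The route rests on folding the octalin from an acyclic chain: disconnection of C4–C5 and C9–C10 leads to geranyl acetoacetate 4. One proton-initiated, ligand-controlled bicyclization closes rings A and B, sets C5 and quaternary C10, and leaves a C8 ketone and C9 ester that mark the future C8=C9 alkene (enol triflate, methyl coupling) and supply C11 as an allylic electrophile. No terpenoid lactone has to be lengthened; the Z-alkene comes from a Wittig reaction of α-silyloxy ketone 17 with a ylide that already carries C16 and the butenolide, masked as a silyloxyfuran, so neither an alkyne difunctionalization nor a furan photooxygenation is needed.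

Key step: step 2

Remark on numbering: C1–C10 are the octalin carbons (gem-dimethyl on C4, methyls on C8 and C10), C11–C16 the chain, C24 the CH2OH carbon, and C17 (ring carbon bearing C16), C18, C19 (C=O) and C25 (OCH2) the butenolide.
Abbreviations: octalinyl = (4aS,8aS)-2,5,5,8a-tetramethyl-3,4,4a,5,6,7,8,8a-octahydronaphthalen-1-yl; TBS = tert-butyldimethylsilyl.
Assumption: the (R)-binaphthol-derived acid of step 2 is taken to give the (5S,10S) series, as it does with oxygen-terminated homofarnesyl substrates; the (S)-ligand would be used if the sense were opposite.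

Step 1
Reactants: 1 geranyl bromide, (2E)-1-bromo-3,7-dimethylocta-2,6-diene; 2 methyl acetoacetate
Product: 4 methyl (6E)-7,11-dimethyl-3-oxododeca-6,10-dienoate, via acetoacetate dianion 3 (not isolated)
Conditions: 2, NaH, THF, 0 °C; n-BuLi, 0 °C; then 1, 0 °C → rt; aq. HCl
Reagents that add atoms: none
Why: γ-Alkylation of a β-keto ester dianion, in which the more basic terminal carbanion displaces the primary allylic bromide by SN2, the E alkene is carried over unchanged and no stereocentre is formed.

Step 2
Reactants: 4 methyl (6E)-7,11-dimethyl-3-oxododeca-6,10-dienoate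
Product: 6 methyl (1R,4aS,8aS)-5,5,8a-trimethyl-2-oxodecahydronaphthalene-1-carboxylate, via monocyclic keto ester 5 (not isolated)
Conditions: SnCl4·(R)-2′-[(2-fluorophenyl)methoxy]-1,1′-binaphthalen-2-ol (preformed 1:1 complex, 2 equiv), toluene, −78 °C, to full consumption of 4; then SnCl4 (2 equiv), CH2Cl2, −78 → 0 °C
Reagents that add atoms: none
Why: Proposed new method: the chiral Lewis-acid-assisted Brønsted acid (the phenolic proton made strongly acidic by SnCl4 and held in the binaphthyl pocket) should deliver H+ to C3 of the terminal alkene while C5 of the C5=C10 bond attacks C4 in a chair, and the C10 cation is then taken by the enol carbon C9 of the β-keto ester, with added SnCl4 closing ring B in the same pot for any material that stopped at monocyclic 5. The closest known reaction types are the enantioselective proton-initiated cyclization of homofarnesyl polyenes ending in hydroxyl, carboxyl or aryl groups and the achiral SnCl4 cyclization of β-keto-ester-terminated polyenes; a β-dicarbonyl terminator under the chiral acid is the untested element. Ring A closes by 6-endo addition of the C4 cation to C5 and ring B by 6-endo attack of C9 on the C10 cation, chair–chair, which gives the trans ring fusion. C5 is set by the enantiofacial protonation and ring A closure under ligand control, C10 follows from anti addition across the E-configured C5=C10 bond, and C9 relaxes to the equatorial ester by enolization and is erased in step 3. The step needs enantioselection over the achiral tin-enolate pathway, which the preformed complex and −78 °C (where that pathway is slow) should secure, and C- over O-termination, which the tin chelate of the β-keto ester in the second stage secures.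

Step 3
Reactants: 6 methyl (1R,4aS,8aS)-5,5,8a-trimethyl-2-oxodecahydronaphthalene-1-carboxylate
Product: 8 methyl (4aS,8aS)-5,5,8a-trimethyl-2-{[(trifluoromethyl)sulfonyl]oxy}-3,4,4a,5,6,7,8,8a-octahydronaphthalene-1-carboxylate, via sodium enolate 7 (not isolated)
Conditions: NaH, Et2O, 0 °C; Tf2O, −78 → 0 °C
Reagents that add atoms: trifluoromethanesulfonic anhydride, O=S(=O)(OS(=O)(=O)C(F)(F)F)C(F)(F)F
Why: O-Sulfonylation of the β-keto ester enolate gives the ring-locked enol triflate, which fixes the later alkene at C8=C9 without any elimination regiochemistry and turns C9 into an sp2 carbon.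

Step 4
Reactants: 8 enol triflate
Product: 9 methyl (4aS,8aS)-2,5,5,8a-tetramethyl-3,4,4a,5,6,7,8,8a-octahydronaphthalene-1-carboxylate
Conditions: MeMgBr, Fe(acac)3 (5 mol %), THF–NMP, −30 °C
Reagents that add atoms: methylmagnesium bromide, C[Mg]Br
Why: Iron-catalysed Kumada-type cross-coupling of a β-triflyloxy enoate with a methyl Grignard reagent, which is much faster than addition to the hindered ester, puts the C8 methyl on the tetrasubstituted alkene.

Step 5
Reactants: 9 methyl ester of the octalin acid
Product: 10 (octalinyl)methanol, [(4aS,8aS)-2,5,5,8a-tetramethyl-3,4,4a,5,6,7,8,8a-octahydronaphthalen-1-yl]methanol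
Conditions: i-Bu2AlH, CH2Cl2, −78 → 0 °C; aq. potassium sodium tartrate
Reagents that add atoms: none
Why: 1,2-Hydride reduction of the hindered conjugated ester by i-Bu2AlH gives the primary allylic alcohol, the tetrasubstituted alkene and both stereocentres being inert.

Step 6
Reactants: 10 (octalinyl)methanol
Product: 11 (octalinyl)methyl bromide, (4aS,8aS)-1-(bromomethyl)-2,5,5,8a-tetramethyl-3,4,4a,5,6,7,8,8a-octahydronaphthalene
Conditions: PBr3, pyridine (cat.), Et2O, −10 °C; used crude
Reagents that add atoms: phosphorus tribromide, BrP(Br)Br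
Why: Bromination of a primary allylic alcohol through its phosphite ester (SN2 by bromide), in which the primary bromide on the tetrasubstituted alkene is also the thermodynamic allylic isomer.

Step 7
Reactants: 12 1-[(tert-butyldimethylsilyl)oxy]propan-2-one; 13 1,1-dimethylhydrazine
Product: 14 1-[(tert-butyldimethylsilyl)oxy]propan-2-one N,N-dimethylhydrazone
Conditions: AcOH (cat.), EtOH, reflux
Reagents that add atoms: none
Why: Hydrazone formation by condensation gives the azaenolate precursor that allows regiocontrolled alkylation at the methyl carbon.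

Step 8
Reactants: 11 (octalinyl)methyl bromide; 14 silyloxyacetone dimethylhydrazone
Product: 17 1-[(tert-butyldimethylsilyl)oxy]-4-(octalinyl)butan-2-one, via lithium azaenolate 15 (not isolated), via alkylated hydrazone 16 (not isolated)
Conditions: 14, LiN(i-Pr)2, THF, 0 °C; 11, −78 → 0 °C; then sat. aq. oxalic acid–Et2O, rt
Reagents that add atoms: water, O
Why: Alkylation of an N,N-dimethylhydrazone azaenolate, which forms at the unsubstituted methyl carbon (C12) and attacks the allylic bromide by SN2 at C11 (SN2′ at the fully substituted C8 is blocked), followed by mild two-phase hydrolysis that spares the silyl ether.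

Step 9
Reactants: 18 4-bromofuran-2(5H)-one
Product: 19 4-(tributylstannyl)furan-2(5H)-one
Conditions: (Bu3Sn)2, Pd(PPh3)4 (cat.), toluene, 100 °C
Reagents that add atoms: hexabutylditin, CCCC[Sn](CCCC)(CCCC)[Sn](CCCC)(CCCC)CCCC
Why: Palladium-catalysed stannylation of a vinylogous acyl bromide with a distannane (oxidative addition, Sn–Sn transmetalation, reductive elimination).

Step 10
Reactants: 19 4-(tributylstannyl)furan-2(5H)-one; 20 3-chloropropanoyl chloride
Product: 21 4-(3-chloropropanoyl)furan-2(5H)-one
Conditions: PdCl2(PPh3)2 (cat.), toluene, 70 °C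
Reagents that add atoms: none
Why: Stille acylation, in which the acyl-palladium chloride transmetalates with the vinylstannane and reductive elimination forms the C16–C17 bond, the alkyl chloride being inert to zerovalent palladium at this temperature.

Step 11
Reactants: 21 4-(3-chloropropanoyl)furan-2(5H)-one
Product: 22 4-[(1R)-3-chloro-1-hydroxypropyl]furan-2(5H)-one
Conditions: (S)-1-methyl-3,3-diphenyltetrahydro-1H,3H-pyrrolo[1,2-c][1,3,2]oxazaborole (0.2 equiv), BH3·SMe2, THF, −20 °C; MeOH
Reagents that add atoms: none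
Why: Corey–Bakshi–Shibata reduction, in which the ketone binds the oxazaborolidine with the sp2 butenolide as the large group and CH2CH2Cl as the small one, so that the (S)-catalyst delivers hydride to the face giving the 16R carbinol, as it does with aryl alkyl ketones.

Step 12
Reactants: 22 4-[(1R)-3-chloro-1-hydroxypropyl]furan-2(5H)-one
Product: 24 [(3R)-3-hydroxy-3-(5-oxo-2,5-dihydrofuran-3-yl)propyl]triphenylphosphonium iodide, via iodo alcohol 23 (not isolated)
Conditions: NaI, PPh3, MeCN, reflux
Reagents that add atoms: sodium iodide, [Na+].[I-]; triphenylphosphine, c1ccccc1P(c1ccccc1)c1ccccc1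
Why: Finkelstein exchange followed by SN2 quaternization of triphenylphosphine at primary C14 under neutral conditions, which leave the butenolide and C16 untouched.

Step 13
Reactants: 24 hydroxy phosphonium iodide
Product: 25 {(3R)-3-[(tert-butyldimethylsilyl)oxy]-3-{5-[(tert-butyldimethylsilyl)oxy]furan-3-yl}propyl}triphenylphosphonium iodide
Conditions: t-BuMe2SiOTf (2.5 equiv), Et3N, CH2Cl2, 0 °C; aq. NaHCO3, then aq. NaI wash; used without chromatography
Reagents that add atoms: tert-butyldimethylsilyl trifluoromethanesulfonate, CC(C)(C)[Si](C)(C)OS(=O)(=O)C(F)(F)F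
Why: Silyl triflate–amine silylation of the alcohol together with O-silylation and ring CH2 deprotonation of the butenolide to the aromatic 2-silyloxyfuran, which removes the acidic γ-hydrogens before ylide formation while the amine is too weak to touch the phosphonium salt or C16.

Step 14
Reactants: 25 bis-silylated phosphonium iodide; 17 1-[(tert-butyldimethylsilyl)oxy]-4-(octalinyl)butan-2-one
Product: 27 (1R,3Z)-1-{5-[(TBS)oxy]furan-3-yl}-4-{[(TBS)oxy]methyl}-6-(octalinyl)hex-3-en-1-ol TBS ether, via phosphonium ylide 26 (not isolated)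
Conditions: 25, NaN(SiMe3)2 (1.0 equiv), THF, −78 °C; then 17, THF–HMPA, −78 °C → rt
Reagents that add atoms: none
Why: Wittig olefination of an α-alkoxy ketone with a non-stabilised, lithium-free ylide, a combination known to place the CH2O group cis to the new alkyl chain, forms C13=C14 as the Z isomer, while the silyloxyfuran has no acidic hydrogen and C16 is not touched.

Step 15
Reactants: 27 tris-silylated Wittig product
Product: 29 4-[(1R,3Z)-1-hydroxy-4-(hydroxymethyl)-6-(octalinyl)hex-3-en-1-yl]furan-2(5H)-one (CNP0224983.2), via bis-silyl butenolide 28 (not isolated)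
Conditions: HF·pyridine, pyridine, THF, 0 °C → rt
Reagents that add atoms: none
Why: Fluoride-mediated desilylation, in which the silyloxyfuran is cleaved first and protonated at C25 to the conjugated butenolide and both silyl ethers then fall under buffered conditions that neither epimerise C16 nor move the alkenes.

Compound list
1 | geranyl bromide, (2E)-1-bromo-3,7-dimethylocta-2,6-diene | CC(C)=CCC/C(C)=C/CBr | starting material
2 | methyl acetoacetate | CC(=O)CC(=O)OC | starting material
3 | sodium lithium dianion of methyl acetoacetate | [Na+].[Li+].[CH2-]C(=O)[CH-]C(=O)OC | intermediate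
4 | methyl (6E)-7,11-dimethyl-3-oxododeca-6,10-dienoate | COC(=O)CC(=O)CC/C=C(C)/CCC=C(C)C | intermediate
5 | methyl 3-oxo-5-[(1S)-2,6,6-trimethylcyclohex-2-en-1-yl]pentanoate (monocyclic keto ester, may be accompanied by its ring double-bond isomers) | COC(=O)CC(=O)CC[C@@H]1C(C)=CCCC1(C)C | intermediate
6 | methyl (1R,4aS,8aS)-5,5,8a-trimethyl-2-oxodecahydronaphthalene-1-carboxylate | O=C1[C@H](C(=O)OC)[C@@]2(C)CCCC(C)(C)[C@@H]2CC1 | intermediate
7 | sodium enolate of 6 | [Na+].[O-]C1=C(C(=O)OC)[C@@]2(C)CCCC(C)(C)[C@@H]2CC1 | intermediate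
8 | methyl (4aS,8aS)-5,5,8a-trimethyl-2-{[(trifluoromethyl)sulfonyl]oxy}-3,4,4a,5,6,7,8,8a-octahydronaphthalene-1-carboxylate | FC(F)(F)S(=O)(=O)OC1=C(C(=O)OC)[C@@]2(C)CCCC(C)(C)[C@@H]2CC1 | intermediate
9 | methyl (4aS,8aS)-2,5,5,8a-tetramethyl-3,4,4a,5,6,7,8,8a-octahydronaphthalene-1-carboxylate | CC1=C(C(=O)OC)[C@@]2(C)CCCC(C)(C)[C@@H]2CC1 | intermediate
10 | (octalinyl)methanol | CC1=C(CO)[C@@]2(C)CCCC(C)(C)[C@@H]2CC1 | intermediate
11 | (octalinyl)methyl bromide | CC1=C(CBr)[C@@]2(C)CCCC(C)(C)[C@@H]2CC1 | intermediate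
12 | 1-[(tert-butyldimethylsilyl)oxy]propan-2-one | CC(=O)CO[Si](C)(C)C(C)(C)C | starting material
13 | 1,1-dimethylhydrazine | CN(C)N | starting material
14 | 1-[(tert-butyldimethylsilyl)oxy]propan-2-one N,N-dimethylhydrazone | CC(CO[Si](C)(C)C(C)(C)C)=NN(C)C | intermediate
15 | lithium azaenolate of 14 (metalated at the methyl carbon) | [Li+].[CH2-]C(CO[Si](C)(C)C(C)(C)C)=NN(C)C | intermediate
16 | 1-[(tert-butyldimethylsilyl)oxy]-4-(octalinyl)butan-2-one N,N-dimethylhydrazone | CC1=C(CCC(CO[Si](C)(C)C(C)(C)C)=NN(C)C)[C@@]2(C)CCCC(C)(C)[C@@H]2CC1 | intermediate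
17 | 1-[(tert-butyldimethylsilyl)oxy]-4-(octalinyl)butan-2-one | CC1=C(CCC(=O)CO[Si](C)(C)C(C)(C)C)[C@@]2(C)CCCC(C)(C)[C@@H]2CC1 | intermediate
18 | 4-bromofuran-2(5H)-one | O=C1OCC(Br)=C1 | starting material
19 | 4-(tributylstannyl)furan-2(5H)-one | O=C1OCC([Sn](CCCC)(CCCC)CCCC)=C1 | intermediate
20 | 3-chloropropanoyl chloride | O=C(Cl)CCCl | starting material
21 | 4-(3-chloropropanoyl)furan-2(5H)-one | O=C(CCCl)C1=CC(=O)OC1 | intermediate
22 | 4-[(1R)-3-chloro-1-hydroxypropyl]furan-2(5H)-one | ClCC[C@@H](O)C1=CC(=O)OC1 | intermediate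
23 | 4-[(1R)-1-hydroxy-3-iodopropyl]furan-2(5H)-one | ICC[C@@H](O)C1=CC(=O)OC1 | intermediate
24 | [(3R)-3-hydroxy-3-(5-oxo-2,5-dihydrofuran-3-yl)propyl]triphenylphosphonium iodide | [I-].O[C@H](CC[P+](c1ccccc1)(c1ccccc1)c1ccccc1)C1=CC(=O)OC1 | intermediate
25 | {(3R)-3-[(tert-butyldimethylsilyl)oxy]-3-{5-[(tert-butyldimethylsilyl)oxy]furan-3-yl}propyl}triphenylphosphonium iodide | [I-].CC(C)(C)[Si](C)(C)O[C@H](CC[P+](c1ccccc1)(c1ccccc1)c1ccccc1)c1coc(O[Si](C)(C)C(C)(C)C)c1 | intermediate
26 | ylide of 25, {(3R)-3-[(TBS)oxy]-3-{5-[(TBS)oxy]furan-3-yl}propylidene}triphenylphosphorane | CC(C)(C)[Si](C)(C)O[C@H](CC=P(c1ccccc1)(c1ccccc1)c1ccccc1)c1coc(O[Si](C)(C)C(C)(C)C)c1 | intermediate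
27 | (1R,3Z)-1-{5-[(TBS)oxy]furan-3-yl}-4-{[(TBS)oxy]methyl}-6-(octalinyl)hex-3-en-1-ol TBS ether | CC1=C(CC/C(=C/C[C@@H](O[Si](C)(C)C(C)(C)C)c3coc(O[Si](C)(C)C(C)(C)C)c3)CO[Si](C)(C)C(C)(C)C)[C@@]2(C)CCCC(C)(C)[C@@H]2CC1 | intermediate
28 | 4-[(1R,3Z)-1-[(TBS)oxy]-4-{[(TBS)oxy]methyl}-6-(octalinyl)hex-3-en-1-yl]furan-2(5H)-one | CC1=C(CC/C(=C/C[C@@H](O[Si](C)(C)C(C)(C)C)C3=CC(=O)OC3)CO[Si](C)(C)C(C)(C)C)[C@@]2(C)CCCC(C)(C)[C@@H]2CC1 | intermediate
29 | 4-[(1R,3Z)-1-hydroxy-4-(hydroxymethyl)-6-(octalinyl)hex-3-en-1-yl]furan-2(5H)-one, CNP0224983.2 | CC1=C(CC/C(=C/C[C@@H](O)C2=CC(=O)OC2)CO)[C@@]2(C)CCCC(C)(C)[C@@H]2CC1 | target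

Total step count: 15. Longest linear sequence: 9 (steps 1–6, 8, 14, 15).

Steps most likely to fail

1. Step 2 (Proposed new method). Ligand exchange between the chiral tin complex and the β-keto ester could release an achiral tin-bound acid, so that protonation outside the chiral pocket erodes the enantiomeric purity; ring B could also close incompletely in the first stage. Keto ester 6 would be the point at which enantiomeric purity is raised by recrystallisation. Fallback, from 4 back to 6: cyclization with SnCl4 alone in CH2Cl2 would give the racemic trans-fused keto ester F1. Condensation with (S)-1-phenylethylamine (AcOH cat., toluene, water removal) would give diastereomeric enamino esters, from which the (4aS,8aS) enamino ester F2 would be separated by crystallization. Dilute aqueous acid would then hydrolyse F2 to 6.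

2. Step 14. The basic ylide could enolize ketone 17 instead of adding to it, the kinetic preference for the Z alkene could be lost with this branched ylide, or the silyloxyfuran could be cleaved before olefination. Fallback, from 17 back to 29, with C16 set late by reagent control instead of being carried in the ylide: Wittig reaction of 17 with the ylide from [2-(1,3-dioxolan-2-yl)ethyl]triphenylphosphonium bromide and NaN(SiMe3)2 would give the Z-configured acetal F3. Mild acetal hydrolysis would give the β,γ-unsaturated aldehyde F4. Nozaki–Hiyama–Kishi coupling of F4 with 18 (CrCl2, NiCl2 cat., DMF) would give the butenolide carbinol F5 as C16 epimers. Dess–Martin oxidation would give ketone F6, and Corey–Bakshi–Shibata reduction with the (S)-oxazaborolidine would give the 16R alcohol F7, which the conditions of step 15 would convert to 29.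

3. Step 10. Transmetalation of the electron-poor vinylstannane could be too slow, so that decarbonylation of the acyl-palladium intermediate or loss of HCl from the β-chloro ketone takes over. Fallback, from 18 back to 21: silylation of 18 with i-Pr3SiOTf and Et3N would give 4-bromo-2-[(triisopropylsilyl)oxy]furan F8. Bromine–lithium exchange (t-BuLi, THF, −78 °C) and acylation with 3-chloro-N-methoxy-N-methylpropanamide would give the silyloxyfuryl ketone F9, and dilute aqueous HCl would unmask the butenolide to give 21.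

Further compounds
F1 | step 2 | racemic methyl (1R*,4aS*,8aS*)-5,5,8a-trimethyl-2-oxodecahydronaphthalene-1-carboxylate (both enantiomers) | O=C1[C@H](C(=O)OC)[C@@]2(C)CCCC(C)(C)[C@@H]2CC1.O=C1[C@@H](C(=O)OC)[C@]2(C)CCCC(C)(C)[C@H]2CC1
F2 | step 2 | methyl (4aS,8aS)-5,5,8a-trimethyl-2-{[(1S)-1-phenylethyl]amino}-3,4,4a,5,6,7,8,8a-octahydronaphthalene-1-carboxylate | c3ccccc3[C@H](C)NC1=C(C(=O)OC)[C@@]2(C)CCCC(C)(C)[C@@H]2CC1
F3 | step 14 | tert-butyl{[(2Z)-4-(1,3-dioxolan-2-yl)-2-[2-(octalinyl)ethyl]but-2-en-1-yl]oxy}dimethylsilane | CC1=C(CC/C(=C/CC3OCCO3)CO[Si](C)(C)C(C)(C)C)[C@@]2(C)CCCC(C)(C)[C@@H]2CC1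
F4 | step 14 | (3Z)-4-{[(tert-butyldimethylsilyl)oxy]methyl}-6-(octalinyl)hex-3-enal | CC1=C(CC/C(=C/CC=O)CO[Si](C)(C)C(C)(C)C)[C@@]2(C)CCCC(C)(C)[C@@H]2CC1
F5 | step 14 | 4-[(3Z)-1-hydroxy-4-{[(tert-butyldimethylsilyl)oxy]methyl}-6-(octalinyl)hex-3-en-1-yl]furan-2(5H)-one (C16 epimers) | CC1=C(CC/C(=C/CC(O)C3=CC(=O)OC3)CO[Si](C)(C)C(C)(C)C)[C@@]2(C)CCCC(C)(C)[C@@H]2CC1
F6 | step 14 | 4-[(3Z)-4-{[(tert-butyldimethylsilyl)oxy]methyl}-6-(octalinyl)hex-3-enoyl]furan-2(5H)-one | CC1=C(CC/C(=C/CC(=O)C3=CC(=O)OC3)CO[Si](C)(C)C(C)(C)C)[C@@]2(C)CCCC(C)(C)[C@@H]2CC1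
F7 | step 14 | 4-[(1R,3Z)-1-hydroxy-4-{[(tert-butyldimethylsilyl)oxy]methyl}-6-(octalinyl)hex-3-en-1-yl]furan-2(5H)-one | CC1=C(CC/C(=C/C[C@@H](O)C3=CC(=O)OC3)CO[Si](C)(C)C(C)(C)C)[C@@]2(C)CCCC(C)(C)[C@@H]2CC1
F8 | step 10 | 4-bromo-2-[(triisopropylsilyl)oxy]furan | Brc1coc(O[Si](C(C)C)(C(C)C)C(C)C)c1
F9 | step 10 | 3-chloro-1-{5-[(triisopropylsilyl)oxy]furan-3-yl}propan-1-one | ClCCC(=O)c1coc(O[Si](C(C)C)(C(C)C)C(C)C)c1
A1 | direct plan | (+)-sclareolide | C[C@]12OC(=O)C[C@@H]1[C@@]1(C)CCCC(C)(C)[C@@H]1CC2
A2 | direct plan | 4-(octalinyl)but-1-yne | CC1=C(CCC#C)[C@@]2(C)CCCC(C)(C)[C@@H]2CC1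
A3 | direct plan | (1R,3Z)-1-(furan-3-yl)-4-(hydroxymethyl)-6-(octalinyl)hex-3-en-1-ol | CC1=C(CC/C(=C/C[C@@H](O)c2ccoc2)CO)[C@@]2(C)CCCC(C)(C)[C@@H]2CC1
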